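**Assumption:** the target has no stereocentre and its diaryl ether axis is not configurationally stable, so it is made as the single achiral compound; ethyl (Z)‑3‑(tributylstannyl)acrylate is taken as a catalogue reagent.

**Retrosynthetic overview**
1. Target 10 ⇐ 7: the two oxygens still missing (5‑OH of the dihydroxycoumarin, O‑1 of the methoxycoumarin) come from two formyl groups by a double Dakin oxidation; the methoxycoumarin pyranone closes as its phenol is unveiled (last ring).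
2. 7 ⇐ 4 + 2 × 5: both C4–C4a bonds are made in one pot from a β‑acylvinyl anion (d3) reagent and two aryl bromides ortho to CHO; the pyranone of the dihydroxycoumarin closes here (first ring).
3. 4 ⇐ 3 (ring bromination); 3 ⇐ 1 + 2 (SNAr diaryl ether). Both benzene rings are bought.
4. No protecting groups: each formyl group first activates or blocks its ring position and later becomes a phenol oxygen.

**Route**

Step 1
Reactants: 1 3,4,5‑trihydroxybenzaldehyde; 2 6‑bromo‑2‑fluoro‑3‑methoxybenzaldehyde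
Product: 3 6‑bromo‑2‑(4‑formyl‑2,6‑dihydroxyphenoxy)‑3‑methoxybenzaldehyde
Conditions: K2CO3 (1.0 equiv), degassed DMSO, Ar, 90–100 °C
Reagents that add atoms: none
Why: SNAr in which one equivalent of carbonate deprotonates only the 4‑OH of 1 (para to CHO, the most acidic OH) and this phenoxide displaces the fluoride of 2, activated by the ortho formyl group (F far better than Br as leaving group); no stereocentre is formed.

Step 2
Reactants: 3 6‑bromo‑2‑(4‑formyl‑2,6‑dihydroxyphenoxy)‑3‑methoxybenzaldehyde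
Product: 4 6‑bromo‑2‑(3‑bromo‑4‑formyl‑2,6‑dihydroxyphenoxy)‑3‑methoxybenzaldehyde
Conditions: NBS (1.0 equiv), MeCN, −20 → 0 °C
Reagents that add atoms: N‑bromosuccinimide, O=C1CCC(=O)N1Br
Why: Electrophilic aromatic bromination at one of the two equivalent free positions of the resorcinol ring (ortho to one OH, para to the other), while the other ring is deactivated by CHO and Br.

Step 3
Reactants: 4 6‑bromo‑2‑(3‑bromo‑4‑formyl‑2,6‑dihydroxyphenoxy)‑3‑methoxybenzaldehyde; 5 ethyl (Z)‑3‑(tributylstannyl)prop‑2‑enoate (2.4 equiv)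
Product: 7 ethyl (2Z)‑3‑{2‑formyl‑3‑[(5‑formyl‑7‑hydroxy‑2‑oxo‑2H‑chromen‑8‑yl)oxy]‑4‑methoxyphenyl}prop‑2‑enoate, via bis‑(Z)‑acrylate 6 (not isolated)
Conditions: PdCl2 (5 mol %), P(t‑Bu)3 (10 mol %), CuI (10 mol %), CsF (4 equiv), DMF, 45–60 °C
Reagents that add atoms: none
Why: Double Stille cross‑coupling in which 5 acts as a β‑acylvinyl anion (d3) reagent, joining the normally electrophilic acrylate β‑carbon to the normally electrophilic ortho‑formyl aryl carbons with retention of Z geometry; on the resorcinol ring the only OH ortho to the new alkene (the other neighbour is CHO) lactonises in the pot, which fixes the 8‑aryloxy rather than 6‑aryloxy coumarin.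

Step 4
Reactants: 7 ethyl (2Z)‑3‑{2‑formyl‑3‑[(5‑formyl‑7‑hydroxy‑2‑oxo‑2H‑chromen‑8‑yl)oxy]‑4‑methoxyphenyl}prop‑2‑enoate
Product: 10 5,7‑dihydroxy‑8‑[(7‑methoxy‑2‑oxo‑2H‑chromen‑8‑yl)oxy]‑2H‑chromen‑2‑one, via bis‑formate 8 (not isolated), via phenolic (Z)‑cinnamate 9 (not isolated)
Conditions: mCPBA (2.5 equiv), CH2Cl2, 0 °C → rt; then Et3N, MeOH, rt → 40 °C
Reagents that add atoms: mCPBA (3‑chloroperoxybenzoic acid), O=C(OO)c1cccc(Cl)c1
Why: Double Baeyer–Villiger (Dakin‑type) oxidation in which each formyl group has an ortho or para aryloxy donor and is twisted by its neighbours, so the aryl group migrates; methanolysis of the two aryl formates frees the 5‑OH and the phenol next to the (Z)‑acrylate, which lactonises to the second coumarin.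

**Compound list**
1 | 3,4,5‑trihydroxybenzaldehyde | O=Cc1cc(O)c(O)c(O)c1 | starting material
2 | 6‑bromo‑2‑fluoro‑3‑methoxybenzaldehyde | COc1ccc(Br)c(C=O)c1F | starting material
3 | 6‑bromo‑2‑(4‑formyl‑2,6‑dihydroxyphenoxy)‑3‑methoxybenzaldehyde | COc1ccc(Br)c(C=O)c1Oc1c(O)cc(C=O)cc1O | intermediate
4 | 6‑bromo‑2‑(3‑bromo‑4‑formyl‑2,6‑dihydroxyphenoxy)‑3‑methoxybenzaldehyde | COc1ccc(Br)c(C=O)c1Oc1c(O)cc(C=O)c(Br)c1O | intermediate
5 | ethyl (Z)‑3‑(tributylstannyl)prop‑2‑enoate | CCCC[Sn](CCCC)(CCCC)/C=C\C(=O)OCC | starting material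
6 | ethyl (2Z)‑3‑{3‑[3‑((1Z)‑3‑ethoxy‑3‑oxoprop‑1‑en‑1‑yl)‑4‑formyl‑2,6‑dihydroxyphenoxy]‑2‑formyl‑4‑methoxyphenyl}prop‑2‑enoate (not isolated) | CCOC(=O)/C=C\c1ccc(OC)c(Oc2c(O)cc(C=O)c(/C=C\C(=O)OCC)c2O)c1C=O | intermediate
7 | ethyl (2Z)‑3‑{2‑formyl‑3‑[(5‑formyl‑7‑hydroxy‑2‑oxo‑2H‑chromen‑8‑yl)oxy]‑4‑methoxyphenyl}prop‑2‑enoate | CCOC(=O)/C=C\c1ccc(OC)c(Oc2c(O)cc(C=O)c3ccc(=O)oc23)c1C=O | intermediate
8 | ethyl (2Z)‑3‑{2‑(formyloxy)‑3‑[(5‑(formyloxy)‑7‑hydroxy‑2‑oxo‑2H‑chromen‑8‑yl)oxy]‑4‑methoxyphenyl}prop‑2‑enoate (not isolated) | CCOC(=O)/C=C\c1ccc(OC)c(Oc2c(O)cc(OC=O)c3ccc(=O)oc23)c1OC=O | intermediate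
9 | ethyl (2Z)‑3‑{3‑[(5,7‑dihydroxy‑2‑oxo‑2H‑chromen‑8‑yl)oxy]‑2‑hydroxy‑4‑methoxyphenyl}prop‑2‑enoate (not isolated) | CCOC(=O)/C=C\c1ccc(OC)c(Oc2c(O)cc(O)c3ccc(=O)oc23)c1O | intermediate
10 | 5,7‑dihydroxy‑8‑[(7‑methoxy‑2‑oxo‑2H‑chromen‑8‑yl)oxy]‑2H‑chromen‑2‑one | COc1ccc2ccc(=O)oc2c1Oc1c(O)cc(O)c2ccc(=O)oc12 | target

**Totals**
Total step count: 4. Longest linear sequence: 4 steps (1/2 → 3 → 4 → 7 → 10).

**Three steps most likely to fail, with fallbacks**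

Step 1 (SNAr of unprotected gallaldehyde). The risks are arylation at O‑3, base‑mediated Smiles migration of the aryl group from O‑4 to O‑3, and air oxidation of the pyrogallol. The fallback sets out from 1 and protects the flanking oxygens. Perbenzylation (BnBr, K2CO3, DMF) gives 3,4,5‑tris(benzyloxy)benzaldehyde F1. One equivalent of BCl3 with pentamethylbenzene at −78 °C removes the central, doubly flanked benzyl group to give 3,5‑bis(benzyloxy)‑4‑hydroxybenzaldehyde F2. SNAr of F2 with 2 (K2CO3, DMF, 110 °C), now without any neighbouring OH, gives 2‑[2,6‑bis(benzyloxy)‑4‑formylphenoxy]‑6‑bromo‑3‑methoxybenzaldehyde F3. Excess BCl3/pentamethylbenzene at −78 °C removes both benzyl groups and the fallback comes back to the route at 3.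

Step 3 (double Stille annulation). The risks are incomplete second coupling, protodestannylation by the free phenols, and Z→E isomerisation of the acrylate that cannot yet lactonise. The fallback sets out from 4 and makes the same bonds with a boron d3 reagent, setting the geometry afterwards with light. Suzuki coupling of 4 with ethyl (E)‑3‑(4,4,5,5‑tetramethyl‑1,3,2‑dioxaborolan‑2‑yl)prop‑2‑enoate F4 (Pd(dppf)Cl2, K3PO4, dioxane/H2O, 80 °C) gives the bis‑(E)‑acrylate F5. Photocatalytic E→Z isomerisation (riboflavin, 402 nm, MeCN/MeOH) passes through the half‑isomerised diester F6, whose resorcinol‑ring (Z)‑acrylate lactonises at once. This leaves a mixture of 7 and its (E)‑acrylate isomer F7. The mixture is taken through the step 4 conditions: 7 gives 10, while F7 gives the (E)‑bis‑formate F8 and then the (E)‑hydroxycinnamate F9. A second irradiation under the same conditions isomerises and lactonises F9, and the fallback comes back to the route at 10.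

Step 4 (double Dakin). The main risk is at the coumarin 5‑carbaldehyde, which has only one para donor and two meta acceptors, so hydride migration to the carboxylic acid may compete with aryl migration. The fallback sets out from 2 and masks that oxygen as an acetyl group, for which aryl migration is the only Baeyer–Villiger pathway. SNAr of 3',4',5'‑trihydroxyacetophenone F10 with 2 (as in step 1) gives 2‑(4‑acetyl‑2,6‑dihydroxyphenoxy)‑6‑bromo‑3‑methoxybenzaldehyde F11. NBS (as in step 2) gives 2‑(4‑acetyl‑3‑bromo‑2,6‑dihydroxyphenoxy)‑6‑bromo‑3‑methoxybenzaldehyde F12. Double Stille coupling with 5 (as in step 3) gives the acetyl bis‑(Z)‑acrylate F13, which lactonises in the pot to the 5‑acetylcoumarin F14. mCPBA with catalytic TFA in CH2Cl2 at rt converts the aldehyde to the formate and the ketone to the acetate, giving the acetate–formate F15. K2CO3/MeOH followed by AcOH cleaves both esters and the fallback comes back to the route at 9, which lactonises to 10 as in step 4.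

**Further compounds**
F1 | step 1 | 3,4,5‑tris(benzyloxy)benzaldehyde | O=Cc1cc(OCc2ccccc2)c(OCc2ccccc2)c(OCc2ccccc2)c1
F2 | step 1 | 3,5‑bis(benzyloxy)‑4‑hydroxybenzaldehyde | O=Cc1cc(OCc2ccccc2)c(O)c(OCc2ccccc2)c1
F3 | step 1 | 2‑[2,6‑bis(benzyloxy)‑4‑formylphenoxy]‑6‑bromo‑3‑methoxybenzaldehyde | COc1ccc(Br)c(C=O)c1Oc1c(OCc2ccccc2)cc(C=O)cc1OCc1ccccc1
F4 | step 3 | ethyl (E)‑3‑(4,4,5,5‑tetramethyl‑1,3,2‑dioxaborolan‑2‑yl)prop‑2‑enoate | CCOC(=O)/C=C/B1OC(C)(C)C(C)(C)O1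
F5 | step 3 | ethyl (2E)‑3‑{3‑[3‑((1E)‑3‑ethoxy‑3‑oxoprop‑1‑en‑1‑yl)‑4‑formyl‑2,6‑dihydroxyphenoxy]‑2‑formyl‑4‑methoxyphenyl}prop‑2‑enoate | CCOC(=O)/C=C/c1ccc(OC)c(Oc2c(O)cc(C=O)c(/C=C/C(=O)OCC)c2O)c1C=O
F6 | step 3 | ethyl (2E)‑3‑{3‑[3‑((1Z)‑3‑ethoxy‑3‑oxoprop‑1‑en‑1‑yl)‑4‑formyl‑2,6‑dihydroxyphenoxy]‑2‑formyl‑4‑methoxyphenyl}prop‑2‑enoate | CCOC(=O)/C=C/c1ccc(OC)c(Oc2c(O)cc(C=O)c(/C=C\C(=O)OCC)c2O)c1C=O
F7 | step 3 | ethyl (2E)‑3‑{2‑formyl‑3‑[(5‑formyl‑7‑hydroxy‑2‑oxo‑2H‑chromen‑8‑yl)oxy]‑4‑methoxyphenyl}prop‑2‑enoate | CCOC(=O)/C=C/c1ccc(OC)c(Oc2c(O)cc(C=O)c3ccc(=O)oc23)c1C=O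
F8 | step 3 | ethyl (2E)‑3‑{2‑(formyloxy)‑3‑[(5‑(formyloxy)‑7‑hydroxy‑2‑oxo‑2H‑chromen‑8‑yl)oxy]‑4‑methoxyphenyl}prop‑2‑enoate | CCOC(=O)/C=C/c1ccc(OC)c(Oc2c(O)cc(OC=O)c3ccc(=O)oc23)c1OC=O
F9 | step 3 | ethyl (2E)‑3‑{3‑[(5,7‑dihydroxy‑2‑oxo‑2H‑chromen‑8‑yl)oxy]‑2‑hydroxy‑4‑methoxyphenyl}prop‑2‑enoate | CCOC(=O)/C=C/c1ccc(OC)c(Oc2c(O)cc(O)c3ccc(=O)oc23)c1O
F10 | step 4 | 3',4',5'‑trihydroxyacetophenone | CC(=O)c1cc(O)c(O)c(O)c1
F11 | step 4 | 2‑(4‑acetyl‑2,6‑dihydroxyphenoxy)‑6‑bromo‑3‑methoxybenzaldehyde | COc1ccc(Br)c(C=O)c1Oc1c(O)cc(C(C)=O)cc1O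
F12 | step 4 | 2‑(4‑acetyl‑3‑bromo‑2,6‑dihydroxyphenoxy)‑6‑bromo‑3‑methoxybenzaldehyde | COc1ccc(Br)c(C=O)c1Oc1c(O)cc(C(C)=O)c(Br)c1O
F13 | step 4 | ethyl (2Z)‑3‑{3‑[4‑acetyl‑3‑((1Z)‑3‑ethoxy‑3‑oxoprop‑1‑en‑1‑yl)‑2,6‑dihydroxyphenoxy]‑2‑formyl‑4‑methoxyphenyl}prop‑2‑enoate | CCOC(=O)/C=C\c1ccc(OC)c(Oc2c(O)cc(C(C)=O)c(/C=C\C(=O)OCC)c2O)c1C=O
F14 | step 4 | ethyl (2Z)‑3‑{3‑[(5‑acetyl‑7‑hydroxy‑2‑oxo‑2H‑chromen‑8‑yl)oxy]‑2‑formyl‑4‑methoxyphenyl}prop‑2‑enoate | CCOC(=O)/C=C\c1ccc(OC)c(Oc2c(O)cc(C(C)=O)c3ccc(=O)oc23)c1C=O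
F15 | step 4 | ethyl (2Z)‑3‑{3‑[(5‑acetoxy‑7‑hydroxy‑2‑oxo‑2H‑chromen‑8‑yl)oxy]‑2‑(formyloxy)‑4‑methoxyphenyl}prop‑2‑enoate | CCOC(=O)/C=C\c1ccc(OC)c(Oc2c(O)cc(OC(C)=O)c3ccc(=O)oc23)c1OC=O
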